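## Structural features

The target is a 3,5-dihydro-2H-1-benzofuran-6-one. A dihydrofuran ring (O1, C2, C3, C3a, C7a) is fused along C3a–C7a to a six-membered carbocycle that is a linearly conjugated dienone (C6=O, C7=C7a, C3a=C4) with an sp3 carbon at C5. C2 (3,4,5-trimethoxyphenyl) and C3 (methyl) are adjacent stereocentres in a trans (2S,3S) relationship. The third stereocentre, C5 (R), is quaternary, carries allyl and methoxy, and is separated from the other two by the sp2 atoms C3a and C4, so it cannot be set by relay from them. Four neighbouring ring carbons carry oxygen: C5 (OMe), C6 (C=O), C7 (OMe) and C7a (O1). The fragile parts are the allyl/methoxy quaternary centre of the dienone (allyl migration with aromatisation in strong acid, [3,3] shifts via alkoxides or heat), the C7=C7a enol ether, the electron-rich benzylic C2–O1 bond and the terminal alkene. The real difficulty is the dearomatised, fully oxygenated carbocycle with its isolated C5 stereocentre, not the trans C2/C3 pair. The key step exploits the fact that C5, C6, C7 and C7a map onto the four carbons of a squaric ester, so only C3a and C4 must come from elsewhere, namely from an alkyne that already carries C3 and C2.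

## Logic of the disconnections

19 ⇒ 17 (through 18). The O1–C7a bond is cut, C7a is returned to a ketone and the C6 ketone to its methyl enol ether. The C7a enol ether/C6 ketone pair of 19 is a transposed vinylogous ester, so the furan ring can be opened without changing the oxidation level. This leaves a monocyclic dienone with O1 stored as a silyl ether. The forward step must add O1 to C7a (five-membered closure) and expel methanol from C6 under acid mild enough to spare C5 and the benzylic C2–O1 bond.

17 ⇒ 16. The O–CH3 bond at C5 is cut. This exposes a tertiary alcohol that is the direct product of a carbonyl addition. The forward methylation must work on a hindered, doubly allylic hydroxyl without generating a free alkoxide that could trigger a [3,3] shift of the allyl group.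

16 ⇒ 12 + 15. The C5–CH2 bond is cut, because C5 of 16 is a former quinone carbonyl. This removes the only stereocentre outside the side chain and leads to a planar ring. The forward step must be 1,2-selective, must choose C5 over C7a, and must choose one face of C5 under external control. 15 is cut at the B–C bond to 13 and 14.

12 ⇒ 9 (through 11 and 10). The C3a–C7a bond is cut and the C5–C7a bond of the four-membered ring is restored. The six-membered ring is thereby reduced to a cyclobutenone plus an alkyne, and every ring substituent of 12 is placed by the connectivity of 9. The hydroxyl of 9 is left free to serve as hydrogen donor for C4, and the alkyne substituent is a plain secondary alkyl group. The forward step needs thermal opening with the right sense of rotation, six- and not five-membered closure, and no damage to the propargylic stereocentre.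

9 ⇒ 6 + 7 (through 8). The bond between C5 and C4 (carbinol carbon to alkyne carbon) is cut. This is the convergent step that joins the stereodefined fragment to the ring precursor. It needs mono-addition of 8 to one carbonyl of 7.

6 ⇒ 5. The O–Si bond is cut. The silyl ether hides O1 from the base of the acetylide step and from the boron reagent.

5 ⇒ 3 + 2 (through 4). The C2–C3 bond is cut. Both side-chain stereocentres arise in one step from an achiral aldehyde and a three-carbon unit whose single stereocentre is bought. The forward step needs anti diastereoselection and faithful chirality transfer.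

2 ⇒ 1. The S–O bond is cut. This is an activation that does not touch the stereocentre.

## Other disconnections considered

Alternative 1: The cut is the C3–C3a bond, with the C3 methyl traced back to an ester carbon. In the forward sense the (2S)-flavanone A1 would be treated with PhI(OAc)2 and H2SO4 in trimethyl orthoformate. The enol ether is attacked at C3 by the trivalent iodine reagent, the ring A carbon shifts from the carbonyl carbon to C3 with loss of iodobenzene, and the former carbonyl carbon leaves the ring as the methyl ester of the trans dihydrobenzofuran A2.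
- In favour: the ring contraction is an established reaction type for flavanones. C3 is controlled from C2 (anti migration, and C3 is epimerisable next to the ester, so trans is also the thermodynamic outcome). The O1–C7a bond exists from the start, so no late acid-mediated furan closure is needed; on this point the alternative is better than the chosen plan.
- Against: ring A carries three oxygen substituents and the C2 aryl group three more, so ring oxidation, shift of the C2 aryl group instead of ring A, and dehydrogenation to the flavone all compete. The ester then has to be taken down to methyl (reduction, sulfonylation, hydride displacement) to reach A3.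
- The decisive weakness is the endgame: hydrogenolysis to phenol A4, allylation to ether A5, and a [3,3] shift of A5 into C5 to give 19. That shift runs against aromaticity, can go to C7 as well as C5, can continue to C3a, and has no control over the C5 configuration.
- Comparison: the alternative makes the easy part of the structure (trans C2/C3 on an aromatic core) robustly and postpones the hard part, whereas the chosen plan never makes the carbocycle aromatic. The mechanism is a cationic 1,2-shift against a thermal pericyclic/diradical sequence. The step count would be clearly higher (about twelve to fourteen against nine).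

Alternative 2: The cuts are C2–C3 and O1–C2. Base would release an ortho-quinone methide from sulfone A6. The ylide from sulfonium salt A7 adds at C3, and the phenoxide then displaces the sulfide at C2 to give A3.
- In favour: two bonds, the furan ring and both stereocentres are formed in one step, and trans selectivity follows from the anti-periplanar displacement. For the C2/C3 pair this is better in step economy than the three steps the chosen plan spends on 5 and 6.
- Against: the absolute configuration would need a chiral sulfide in place of the dimethyl sulfide unit of A7, or a chiral catalyst. A methyl-substituted quinone methide can also tautomerise to a vinylphenol.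
- From A3 the route shares the uncontrolled dearomatising endgame of alternative 1 (A4, A5, then 19).
- Comparison: polar annulation on an aromatic ring against ring construction from a four-carbon unit. Alternative 2 is shorter to the bicyclic core, but it is expected to lose that advantage, and control of C5, at the end.

Alternative 3: The cut is the C6–C7 bond. LiN(SiMe3)2 would form the C7 enolate of the methoxymethyl ketone in A8, which attacks the C6 methyl ester (Dieckmann closure) to give the 2-methoxy-1,3-dione enol A9. Desilylation and cyclodehydration of O1 onto C7a would then give 19.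
- In favour: C5 is set before the ring exists, by desymmetrisation of the prochiral malonate A10 with known ester-differentiating chemistry. On the C5 stereocentre this is the better plan, because it avoids face selection on a quinone. The methoxy group at C5 is present from the start, so no hindered tertiary alcohol has to be methylated. The final closure loses water instead of methanol and is at least the equal of the last step chosen here.
- Against: A8 needs a Z-configured trisubstituted enone carrying the bulky side chain, which can isomerise and accept nucleophiles. The amide base can remove the γ-hydrogen at C3 instead of the C7 hydrogen, which would scramble C3. The linear sequence to A8 is long (probably thirteen steps or more).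
- Comparison: alternative 3 builds the carbocycle by a polar condensation with the stereocentre already fixed. The chosen plan builds it in one thermal step with all substituent positions fixed by connectivity, and pays for this with the C5 problem afterwards. The chosen plan is much shorter.

Key step: step 5

Assumptions and remarks:
- Ring positions in the discussion follow the benzofuran numbering of 19 (O1, C2, C3, C3a, C4–C7, C7a), also for monocyclic compounds; systematic names use their own locants.
- The anti side chain of 9 and 12 is (S) at both carbons. This maps onto (2S,3S) of 19 because the C2–O bond is never broken, and it requires the (R) enantiomer of but-3-yn-2-ol.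
- The sense of induction in step 7 is found in one calibration run, which settles the choice of diol enantiomer.
- 15 is prepared (step 6) because the pinacol ester of allylboronic acid would exchange too slowly with the diol catalyst.

## Route

Step 1
Reactants: 1 (R)-but-3-yn-2-ol
Product: 2 (R)-but-3-yn-2-yl methanesulfonate
Conditions: MsCl, Et3N, CH2Cl2, −78 °C → 0 °C; used crude
Reagents that add atoms: methanesulfonyl chloride, CS(=O)(=O)Cl
Why: Sulfonylation of the hydroxyl oxygen does not touch the C–O bond of the stereocentre, so 2 should keep the (R) configuration; it is used without purification because propargylic mesylates are labile.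

Step 2
Reactants: 2 (R)-but-3-yn-2-yl methanesulfonate; 3 3,4,5-trimethoxybenzaldehyde
Product: 5 (1S,2S)-2-methyl-1-(3,4,5-trimethoxyphenyl)but-3-yn-1-ol, via (P)-buta-1,2-dienyl(ethyl)zinc 4 (not isolated)
Conditions: Pd(OAc)2 (5 mol%), PPh3 (5 mol%), Et2Zn (3 equiv), THF, −78 °C → −20 °C; aq. NH4Cl
Reagents that add atoms: none
Why: Marshall propargylation: zerovalent palladium (formed from Pd(OAc)2, PPh3 and Et2Zn) should displace the mesylate in an anti SN2' sense and pass the allenyl group to zinc with retention, giving 4, which adds to 3 through a cyclic six-membered SE2' transition state with the aryl group turned away from the allenyl methyl; C3 (S) comes from the mesylate centre by chirality transfer and C2 (S) is set anti to it in the same event.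

Step 3
Reactants: 5 (1S,2S)-2-methyl-1-(3,4,5-trimethoxyphenyl)but-3-yn-1-ol
Product: 6 tert-butyl(dimethyl){[(1S,2S)-2-methyl-1-(3,4,5-trimethoxyphenyl)but-3-yn-1-yl]oxy}silane
Conditions: TBSCl, imidazole, DMF, rt
Reagents that add atoms: tert-butyldimethylsilyl chloride, CC(C)(C)[Si](C)(C)Cl
Why: Standard silylation of a secondary benzylic alcohol; the silyl ether should survive n-BuLi, the thermolysis, the boron reagent and the methylation, and it is removed only in the last step.

Step 4
Reactants: 6 tert-butyl(dimethyl){[(1S,2S)-2-methyl-1-(3,4,5-trimethoxyphenyl)but-3-yn-1-yl]oxy}silane; 7 dimethyl squarate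
Product: 9 4-[(3S,4S)-4-(tert-butyldimethylsilyloxy)-3-methyl-4-(3,4,5-trimethoxyphenyl)but-1-ynyl]-4-hydroxy-2,3-dimethoxycyclobut-2-en-1-one (both carbinol epimers), via lithium acetylide 8 (not isolated)
Conditions: n-BuLi (1.0 equiv), THF, −78 °C; cannulated into 7, THF, −78 °C; aq. NH4Cl at −78 °C
Reagents that add atoms: none
Why: Deprotonation of the terminal alkyne gives 8, which should add 1,2 to one of the two equivalent carbonyl groups of 7 (known acetylide addition to squaric esters); inverse addition and exactly one equivalent of base are meant to prevent double addition, and the new carbinol centre is of no consequence because it becomes sp2 in step 5.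

Step 5
Reactants: 9 4-[(3S,4S)-4-(tert-butyldimethylsilyloxy)-3-methyl-4-(3,4,5-trimethoxyphenyl)but-1-ynyl]-4-hydroxy-2,3-dimethoxycyclobut-2-en-1-one
Product: 12 5-[(1S,2S)-1-(tert-butyldimethylsilyloxy)-1-(3,4,5-trimethoxyphenyl)propan-2-yl]-2,3-dimethoxy-1,4-benzoquinone, via alkynyl vinylketene 10 (not isolated), via ring diradical 11 (not isolated)
Conditions: degassed p-xylene (0.02 M), 138 °C, argon
Reagents that add atoms: none
Why: This is a Moore cyclisation. Heating should open the cyclobutenone by conrotatory four-electron cleavage of the bond between the carbonyl carbon and the carbinol carbon, the hydroxyl donor turning outward so that the alkynyl group of 10 lies on the side of the ketene. The ketene carbon (future C7a) then bonds to the distal alkyne carbon (future C3a) and closes the six-membered carbocycle in a 6-endo-dig sense as 11, with a σ-radical at C4 and the second spin on the C7a oxygen; transfer of the hydroxyl hydrogen from the C5 oxygen to C4 gives 12. The closest known reaction type is the thermal ring expansion of 4-alkynyl-4-hydroxycyclobutenones from squaric esters to benzoquinones. No stereocentre is formed, both carbinol epimers of 9 converge, and C3 and C2 are spectators beside the alkyne. The selectivity needed is six- against five-membered closure (bonding to the distal and not the proximal alkyne carbon), which the plain secondary alkyl substituent should secure, since no aryl, silyl or alkoxy group stabilises a vinyl radical at the distal carbon. The ring pattern (side chain on C3a next to C7a, hydrogen on C4, methoxy groups on C6 and C7) follows from the connectivity of 9 and cannot vary. Dilution and degassing are meant to keep 11 from intermolecular hydrogen abstraction.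

Step 6
Reactants: 13 allylmagnesium bromide; 14 triisopropyl borate
Product: 15 allyldiisopropoxyborane (diisopropyl prop-2-enylboronate)
Conditions: Et2O, −78 °C → rt; HCl in Et2O (1 equiv), 0 °C; filtration, distillation
Reagents that add atoms: none
Why: Addition of the Grignard reagent to the borate gives the allyltriisopropoxyborate salt and one equivalent of anhydrous acid releases the boronic ester (standard preparation of boronic esters from organomagnesium reagents); the isopropyl ester is chosen because it exchanges readily with a diol catalyst.

Step 7
Reactants: 12 5-[(1S,2S)-1-(tert-butyldimethylsilyloxy)-1-(3,4,5-trimethoxyphenyl)propan-2-yl]-2,3-dimethoxy-1,4-benzoquinone; 15 allyldiisopropoxyborane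
Product: 16 (4R)-6-[(1S,2S)-1-(tert-butyldimethylsilyloxy)-1-(3,4,5-trimethoxyphenyl)propan-2-yl]-4-hydroxy-2,3-dimethoxy-4-(prop-2-enyl)cyclohexa-2,5-dien-1-one
Conditions: 3,3'-dibromo-1,1'-bi-2-naphthol (15 mol%, the enantiomer that gives (4R)-16), PhCF3/toluene 3:1, −35 °C; pH 7 buffer
Reagents that add atoms: none
Why: Proposed new method: diol-catalysed asymmetric allylboration is established for aryl and alkenyl ketones but not for a p-quinone carbonyl; exchange of one isopropoxy group of 15 for the chiral diol should give a more Lewis acidic mixed boronate that binds the C5 carbonyl oxygen and transfers allyl through a chair six-membered transition state (1,2-addition only); C5 should be preferred over C7a because C7a is flanked by two substituted carbons (C3a with the branched side chain, C7 with OMe) while both carbonyls are equally deactivated as vinylogous esters; the C6(OMe) flank is expected to take the pseudo-equatorial place of the large ketone substituent and the C4–H flank the axial place, so that one enantiomer of the diol should deliver allyl to the Si face of C5 (priorities O > C6 > C4) and set (4R) in 16; the closest known reaction type is the 3,3'-dibromo-binaphthol-catalysed allylboration of ketones with allyldiisopropoxyborane.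

Step 8
Reactants: 16 (4R)-6-[(1S,2S)-1-(tert-butyldimethylsilyloxy)-1-(3,4,5-trimethoxyphenyl)propan-2-yl]-4-hydroxy-2,3-dimethoxy-4-(prop-2-enyl)cyclohexa-2,5-dien-1-one
Product: 17 (4R)-6-[(1S,2S)-1-(tert-butyldimethylsilyloxy)-1-(3,4,5-trimethoxyphenyl)propan-2-yl]-2,3,4-trimethoxy-4-(prop-2-enyl)cyclohexa-2,5-dien-1-one
Conditions: MeI (excess), Ag2O, 4 Å MS, MeCN, 40 °C, dark
Reagents that add atoms: iodomethane, CI
Why: Purdie methylation alkylates the tertiary, doubly allylic hydroxyl without a free alkoxide, which should avoid an alkoxide-accelerated [3,3] shift of the allyl group; only the O–H bond is replaced, so the configuration at the quaternary carbon is unchanged, and the silyl ether and enol ethers are inert.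

Step 9
Reactants: 17 (4R)-6-[(1S,2S)-1-(tert-butyldimethylsilyloxy)-1-(3,4,5-trimethoxyphenyl)propan-2-yl]-2,3,4-trimethoxy-4-(prop-2-enyl)cyclohexa-2,5-dien-1-one
Product: 19 (2S,3S,5R)-5,7-dimethoxy-3-methyl-5-(prop-2-enyl)-2-(3,4,5-trimethoxyphenyl)-3,5-dihydro-2H-1-benzofuran-6-one (CNP0080458.1), via hydroxy dienone 18 (not isolated)
Conditions: 48% aq. HF/MeCN (1:19), 0 °C → rt
Reagents that add atoms: water, O
Why: Aqueous HF should cleave the silyl ether to 18, whose free O1 adds to the C7a carbonyl in a 5-exo-trig sense; under the same acid the former carbonyl oxygen leaves as water, the cation is stabilised by O1 and by the C6 methoxy group, and water adds at C6 and expels methanol (an intramolecular variant of the Stork–Danheiser transposition of a β-alkoxy enone), which gives the C6 ketone and the C7=C7a enol ether; the C2–O1 bond is never broken, so (2S,3S) is kept, and C5 is not involved.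

## Compound list

1 | (R)-but-3-yn-2-ol | C#C[C@@H](C)O | starting material
2 | (R)-but-3-yn-2-yl methanesulfonate | C#C[C@@H](C)OS(C)(=O)=O | intermediate
3 | 3,4,5-trimethoxybenzaldehyde | COc1cc(C=O)cc(OC)c1OC | starting material
4 | (P)-buta-1,2-dienyl(ethyl)zinc | CC[Zn]C([H])=[C@@]=C([H])C | intermediate (not isolated)
5 | (1S,2S)-2-methyl-1-(3,4,5-trimethoxyphenyl)but-3-yn-1-ol | C#C[C@H](C)[C@H](O)c1cc(OC)c(OC)c(OC)c1 | intermediate
6 | tert-butyl(dimethyl){[(1S,2S)-2-methyl-1-(3,4,5-trimethoxyphenyl)but-3-yn-1-yl]oxy}silane | C#C[C@H](C)[C@H](O[Si](C)(C)C(C)(C)C)c1cc(OC)c(OC)c(OC)c1 | intermediate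
7 | dimethyl squarate (3,4-dimethoxycyclobut-3-ene-1,2-dione) | COC1=C(OC)C(=O)C1=O | starting material
8 | lithium acetylide of 6, [(3S,4S)-4-(tert-butyldimethylsilyloxy)-3-methyl-4-(3,4,5-trimethoxyphenyl)but-1-ynyl]lithium | [Li]C#C[C@H](C)[C@H](O[Si](C)(C)C(C)(C)C)c1cc(OC)c(OC)c(OC)c1 | intermediate (not isolated)
9 | 4-[(3S,4S)-4-(tert-butyldimethylsilyloxy)-3-methyl-4-(3,4,5-trimethoxyphenyl)but-1-ynyl]-4-hydroxy-2,3-dimethoxycyclobut-2-en-1-one (both carbinol epimers) | COC1=C(OC)C(O)(C#C[C@H](C)[C@H](O[Si](C)(C)C(C)(C)C)c2cc(OC)c(OC)c(OC)c2)C1=O | intermediate
10 | (3Z,7S,8S)-8-(tert-butyldimethylsilyloxy)-4-hydroxy-2,3-dimethoxy-7-methyl-8-(3,4,5-trimethoxyphenyl)octa-1,3-dien-5-yn-1-one (alkynyl vinylketene) | O=C=C(OC)/C(OC)=C(/O)C#C[C@H](C)[C@H](O[Si](C)(C)C(C)(C)C)c1cc(OC)c(OC)c(OC)c1 | intermediate (not isolated)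
11 | 2-[(1S,2S)-1-(tert-butyldimethylsilyloxy)-1-(3,4,5-trimethoxyphenyl)propan-2-yl]-4-hydroxy-5,6-dimethoxyphenoxyl-3-yl diradical | COc1c(OC)c(O)[c]c([C@H](C)[C@H](O[Si](C)(C)C(C)(C)C)c2cc(OC)c(OC)c(OC)c2)c1[O] | intermediate (not isolated)
12 | 5-[(1S,2S)-1-(tert-butyldimethylsilyloxy)-1-(3,4,5-trimethoxyphenyl)propan-2-yl]-2,3-dimethoxy-1,4-benzoquinone | COC1=C(OC)C(=O)C([C@H](C)[C@H](O[Si](C)(C)C(C)(C)C)c2cc(OC)c(OC)c(OC)c2)=CC1=O | intermediate
13 | allylmagnesium bromide (solution in Et2O) | C=CC[Mg]Br | starting material
14 | triisopropyl borate | CC(C)OB(OC(C)C)OC(C)C | starting material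
15 | allyldiisopropoxyborane | C=CCB(OC(C)C)OC(C)C | intermediate
16 | (4R)-6-[(1S,2S)-1-(tert-butyldimethylsilyloxy)-1-(3,4,5-trimethoxyphenyl)propan-2-yl]-4-hydroxy-2,3-dimethoxy-4-(prop-2-enyl)cyclohexa-2,5-dien-1-one | C=CC[C@@]1(O)C=C([C@H](C)[C@H](O[Si](C)(C)C(C)(C)C)c2cc(OC)c(OC)c(OC)c2)C(=O)C(OC)=C1OC | intermediate
17 | (4R)-6-[(1S,2S)-1-(tert-butyldimethylsilyloxy)-1-(3,4,5-trimethoxyphenyl)propan-2-yl]-2,3,4-trimethoxy-4-(prop-2-enyl)cyclohexa-2,5-dien-1-one | C=CC[C@@]1(OC)C=C([C@H](C)[C@H](O[Si](C)(C)C(C)(C)C)c2cc(OC)c(OC)c(OC)c2)C(=O)C(OC)=C1OC | intermediate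
18 | (4R)-6-[(1S,2S)-1-hydroxy-1-(3,4,5-trimethoxyphenyl)propan-2-yl]-2,3,4-trimethoxy-4-(prop-2-enyl)cyclohexa-2,5-dien-1-one | C=CC[C@@]1(OC)C=C([C@H](C)[C@H](O)c2cc(OC)c(OC)c(OC)c2)C(=O)C(OC)=C1OC | intermediate (not isolated)
19 | (2S,3S,5R)-5,7-dimethoxy-3-methyl-5-(prop-2-enyl)-2-(3,4,5-trimethoxyphenyl)-3,5-dihydro-2H-1-benzofuran-6-one | C=CC[C@@]1(OC)C=C2C(=C(OC)C1=O)O[C@H](c1cc(OC)c(OC)c(OC)c1)[C@H]2C | target

## Step count and least certain steps

Total step count: 9 (eight in the main line and one reagent preparation). Longest linear sequence: 8 steps (1 → 2 → 5 → 6 → 9 → 12 → 16 → 17 → 19).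

Step 7 (new method). The most likely failure is poor discrimination between the two faces of C5, because both flanks of the carbonyl are sp2 carbons and differ only by H against OMe. An uncatalysed background addition to the electrophilic quinone would erode selectivity further, and some addition at C7a is conceivable. The fallback uses known chemistry and gives up catalyst control. From 12, unselective 1,2-allylation with the allylindium reagent made from indium powder and allyl bromide in DMF at room temperature (a known reaction of p-quinones) should give 16 together with its C5 epimer, the (4S)-configured quinol F1. The two are diastereomers and would be separated by chromatography, here or after step 9. The route is rejoined at 16 at the cost of about half the material.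

Step 5 (key step). Two processes could divert the diradical pathway. One is bonding of the ketene carbon to the proximal alkyne carbon, which would close a five-membered ring. The other is hydrogen abstraction by the C4 σ-radical from the benzylic C2–H of the side chain (a 1,5-shift) in place of the hydroxyl hydrogen. The fallback replaces the diradical closure by a pericyclic one. From 6, hydrozirconation with Cp2Zr(H)Cl and iodinolysis should give the (E)-alkenyl iodide F2. Iodine–lithium exchange with t-BuLi and addition to 7 gives the 4-alkenyl-4-hydroxycyclobutenone F3. Heating in toluene opens the ring to a dienylketene that closes by six-electron electrocyclisation and tautomerises to the hydroquinone F4. Oxidation with Ag2O returns to the route at 12.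

Step 2. With an aromatic aldehyde the preference for the anti transition state is smaller than with branched aliphatic aldehydes, so anti/syn selectivity may erode. Equilibration of the allenylmetal species before addition would also lower the enantiomeric purity. The fallback sets the same two centres by crotylboration. From 3, Brown crotylboration with the (E)-crotyl reagent derived from (−)-B-methoxydiisopinocampheylborane should give the anti homoallylic alcohol F5. Silylation gives the silyl ether F6, ozonolysis with PPh3 work-up gives the aldehyde F7, and Ohira–Bestmann homologation (K2CO3, MeOH, 0 °C, to limit epimerisation next to the aldehyde) returns to the route at 6.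

Step 8. Methylation of a hindered tertiary hydroxyl with MeI and Ag2O may be slow. Forcing it with a strong base would create an alkoxide that can undergo an accelerated [3,3] shift of the allyl group. The fallback changes the order of events. From 16, treatment with aqueous HF in MeCN (as in step 9) should remove the silyl group and close the furan ring to the tertiary alcohol F8. Its hydroxyl is now next to the C6 ketone and more acidic, and it would be methylated with MeI and Ag2O to return at 19.

Step 9. Acid could also trigger migration of the allyl group from C5 to a neighbouring carbon with aromatisation (a dienone–phenol shift), or ionisation at the benzylic C2 before the closure is complete. The fallback separates the loss of methanol from the acid step. From 17, hydrolysis of the vinylogous ester with LiOH in aqueous THF should give the 1,3-dione enol F9 (the same compound as A9). Buffered desilylation with tetrabutylammonium fluoride and acetic acid gives the hydroxy dione F10. F10 should cyclise with loss of water under pyridinium p-toluenesulfonate and 4 Å molecular sieves, much milder than the conditions of step 9, returning at 19.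

## Further compounds

F1 | step 7 | (4S)-6-[(1S,2S)-1-(tert-butyldimethylsilyloxy)-1-(3,4,5-trimethoxyphenyl)propan-2-yl]-4-hydroxy-2,3-dimethoxy-4-(prop-2-enyl)cyclohexa-2,5-dien-1-one | C=CC[C@]1(O)C=C([C@H](C)[C@H](O[Si](C)(C)C(C)(C)C)c2cc(OC)c(OC)c(OC)c2)C(=O)C(OC)=C1OC
F2 | step 5 | tert-butyl{[(1S,2S,3E)-4-iodo-2-methyl-1-(3,4,5-trimethoxyphenyl)but-3-en-1-yl]oxy}dimethylsilane | I/C=C/[C@H](C)[C@H](O[Si](C)(C)C(C)(C)C)c1cc(OC)c(OC)c(OC)c1
F3 | step 5 | 4-[(1E,3S,4S)-4-(tert-butyldimethylsilyloxy)-3-methyl-4-(3,4,5-trimethoxyphenyl)but-1-enyl]-4-hydroxy-2,3-dimethoxycyclobut-2-en-1-one | COC1=C(OC)C(O)(/C=C/[C@H](C)[C@H](O[Si](C)(C)C(C)(C)C)c2cc(OC)c(OC)c(OC)c2)C1=O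
F4 | step 5 | 5-[(1S,2S)-1-(tert-butyldimethylsilyloxy)-1-(3,4,5-trimethoxyphenyl)propan-2-yl]-2,3-dimethoxybenzene-1,4-diol | COc1c(O)cc([C@H](C)[C@H](O[Si](C)(C)C(C)(C)C)c2cc(OC)c(OC)c(OC)c2)c(O)c1OC
F5 | step 2 | (1S,2S)-2-methyl-1-(3,4,5-trimethoxyphenyl)but-3-en-1-ol | C=C[C@H](C)[C@H](O)c1cc(OC)c(OC)c(OC)c1
F6 | step 2 | tert-butyl(dimethyl){[(1S,2S)-2-methyl-1-(3,4,5-trimethoxyphenyl)but-3-en-1-yl]oxy}silane | C=C[C@H](C)[C@H](O[Si](C)(C)C(C)(C)C)c1cc(OC)c(OC)c(OC)c1
F7 | step 2 | (2R,3S)-3-(tert-butyldimethylsilyloxy)-2-methyl-3-(3,4,5-trimethoxyphenyl)propanal | O=C[C@H](C)[C@H](O[Si](C)(C)C(C)(C)C)c1cc(OC)c(OC)c(OC)c1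
F8 | step 8 | (2S,3S,5R)-5-hydroxy-7-methoxy-3-methyl-5-(prop-2-enyl)-2-(3,4,5-trimethoxyphenyl)-3,5-dihydro-2H-1-benzofuran-6-one | C=CC[C@@]1(O)C=C2C(=C(OC)C1=O)O[C@H](c1cc(OC)c(OC)c(OC)c1)[C@H]2C
F9 | step 9 | (4R)-6-[(1S,2S)-1-(tert-butyldimethylsilyloxy)-1-(3,4,5-trimethoxyphenyl)propan-2-yl]-3-hydroxy-2,4-dimethoxy-4-(prop-2-enyl)cyclohexa-2,5-dien-1-one | C=CC[C@@]1(OC)C=C([C@H](C)[C@H](O[Si](C)(C)C(C)(C)C)c2cc(OC)c(OC)c(OC)c2)C(=O)C(OC)=C1O
F10 | step 9 | (4R)-3-hydroxy-6-[(1S,2S)-1-hydroxy-1-(3,4,5-trimethoxyphenyl)propan-2-yl]-2,4-dimethoxy-4-(prop-2-enyl)cyclohexa-2,5-dien-1-one | C=CC[C@@]1(OC)C=C([C@H](C)[C@H](O)c2cc(OC)c(OC)c(OC)c2)C(=O)C(OC)=C1O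
A1 | alternative 1 | (2S)-7-benzyloxy-6,8-dimethoxy-2-(3,4,5-trimethoxyphenyl)-2,3-dihydrochromen-4-one | COc1cc2c(c(OC)c1OCc1ccccc1)O[C@H](c1cc(OC)c(OC)c(OC)c1)CC2=O
A2 | alternative 1 | methyl (2S,3S)-6-benzyloxy-5,7-dimethoxy-2-(3,4,5-trimethoxyphenyl)-2,3-dihydrobenzofuran-3-carboxylate | COc1cc2c(c(OC)c1OCc1ccccc1)O[C@H](c1cc(OC)c(OC)c(OC)c1)[C@H]2C(=O)OC
A3 | alternative 2 | (2S,3S)-6-benzyloxy-5,7-dimethoxy-3-methyl-2-(3,4,5-trimethoxyphenyl)-2,3-dihydrobenzofuran | COc1cc2c(c(OC)c1OCc1ccccc1)O[C@H](c1cc(OC)c(OC)c(OC)c1)[C@H]2C
A4 | alternative 1 | (2S,3S)-5,7-dimethoxy-3-methyl-2-(3,4,5-trimethoxyphenyl)-2,3-dihydrobenzofuran-6-ol | COc1cc2c(c(OC)c1O)O[C@H](c1cc(OC)c(OC)c(OC)c1)[C@H]2C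
A5 | alternative 1 | (2S,3S)-5,7-dimethoxy-3-methyl-6-(prop-2-enyloxy)-2-(3,4,5-trimethoxyphenyl)-2,3-dihydrobenzofuran | C=CCOc1c(OC)cc2c(c1OC)O[C@H](c1cc(OC)c(OC)c(OC)c1)[C@H]2C
A6 | alternative 2 | 3-benzyloxy-2,4-dimethoxy-6-[1-(4-methylphenylsulfonyl)ethyl]phenol | COc1cc(C(C)S(=O)(=O)c2ccc(C)cc2)c(O)c(OC)c1OCc1ccccc1
A7 | alternative 2 | dimethyl(3,4,5-trimethoxybenzyl)sulfonium tetrafluoroborate | COc1cc(C[S+](C)C)cc(OC)c1OC.F[B-](F)(F)F
A8 | alternative 3 | methyl (2R,3Z)-4-[(1S,2S)-1-(tert-butyldimethylsilyloxy)-1-(3,4,5-trimethoxyphenyl)propan-2-yl]-2,6-dimethoxy-5-oxo-2-(prop-2-enyl)hex-3-enoate | C=CC[C@](OC)(C(=O)OC)/C=C(\C(=O)COC)[C@H](C)[C@H](O[Si](C)(C)C(C)(C)C)c1cc(OC)c(OC)c(OC)c1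
A9 | alternative 3 | (4R)-6-[(1S,2S)-1-(tert-butyldimethylsilyloxy)-1-(3,4,5-trimethoxyphenyl)propan-2-yl]-3-hydroxy-2,4-dimethoxy-4-(prop-2-enyl)cyclohexa-2,5-dien-1-one | C=CC[C@@]1(OC)C=C([C@H](C)[C@H](O[Si](C)(C)C(C)(C)C)c2cc(OC)c(OC)c(OC)c2)C(=O)C(OC)=C1O
A10 | alternative 3 | dimethyl 2-methoxy-2-(prop-2-enyl)propanedioate | C=CCC(OC)(C(=O)OC)C(=O)OC
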